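The earlier runs and the new flask are calculated for an exercise, and the scatter is random.

- The ash flask holds 0.600 M of Q, the limiting reagent, against 0.00120 M of J, so Q held on J is at most 0.200 % of the charge, and I book Z over Q charged as the share turned.

| flask | Q | J | time |
|---|---|---|---|
| ash | 0.600 M | 0.00120 M |  |
| cedar | 1.20 M | 0.00120 M |  |
| oak | 0.600 M | 0.00180 M |  |
| alder | 0.600 M | 0.00120 M | 44 min |

| run | time / min | [Z] / M |
|---|---|---|
| ash run | 0.98 | 0.0210 |
| ash run | 3.0 | 0.0602 |
| ash run | 5.7 | 0.1024 |
| ash run | 9.0 | 0.1387 |
| ash run | 13 | 0.1763 |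
| ash run | 17 | 0.1993 |
| ash run | 22 | 0.2230 |
| cedar run | 0.98 | 0.0318 |
| cedar run | 3.0 | 0.0952 |
| cedar run | 5.7 | 0.1624 |
| cedar run | 9.0 | 0.2387 |
| cedar run | 13 | 0.3089 |
| cedar run | 17 | 0.3570 |
| cedar run | 22 | 0.4126 |
| oak run | 0.98 | 0.0295 |
| oak run | 3.0 | 0.0840 |
| oak run | 5.7 | 0.1385 |
| oak run | 9.0 | 0.1777 |
| oak run | 13 | 0.2165 |
| oak run | 17 | 0.2348 |
| oak run | 22 | 0.2580 |

(readings scatter by 0.002 M)

- Overall: Q -> Z, with J as catalyst.
- Constant volume, constant temperature.
- Bound and free are read together.
- An order is taken over about fifteen percent of the charge, up and down.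

* apparent order in [J] of the starting rate, round the charge of the ash run (the rate where two percent of its Q have turned into Z)
* apparent order in [Q] of the starting rate, round the charge of the ash run (the rate where two percent of its Q have turned into Z) (one fixed amount of Z, the same in the runs compared)
* Z in the alder run at 44 min, as a share of the Q charged

- Ash ledger at 22 min: 0.2230 M stands as Z, which is 37.2 % of the charge, and 0.377 M stands as Q, free and bound together.
- I carry one quantity, the catalyst clock θ: time multiplied by J charged over the J charged in ash, so that one oak minute counts as 1.50 clock minutes.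
- Oak reads 0.1777 M at θ = 13.5 min, and ash reads 0.1763 M at θ = 13 min. Z follows θ across these two flasks, so I put the order in J near 1.
- Alder has the charge of ash, so its θ is its time, 44 min. I take its curve from the ash and oak readings on the shared clock.
- From 13 min to 22 min, the ash share climbs at 0.00865 min⁻¹ around θ = 17.5 min. Over the same minutes in oak, the share climbs at 0.00512 min⁻¹ of clock time around θ = 26.2 min.
- The climb is slower at the later clock time, and if it keeps slowing exponentially, its time constant is 16.7 min.
- Oak's last reading stands at θ = 33.0 min with 43.0 % turned. Continuing to 44 min adds 2.76 %, so my own figure is 45.8 %.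
- The forecast gives 0.95 in J, 0.72 in Q and 45 % for alder, the last on the ground that “the rate falls roughly linearly with fractional conversion”. Its 45 % stands below my 45.8 %.
- The flask gives 1.0 in J, 0.72 in Q and 45.8 % for alder, and all three forecast values stand within their margins.

    J + Q ⇌ JQ, settled at all times (0.8680 L mol⁻¹)
    JQ ⇌ Z + J (56.10 min⁻¹, 40.38 L mol⁻¹ min⁻¹)
    2 J → 2 Oz (40.74 L mol⁻¹ min⁻¹)

- In the alder run, JQ turns to Z and back while 2 J → 2 Oz removes J during the same minutes: at the start 65.8 % of J stands free, and J, free and bound counted together, then falls at 0.0423 min⁻¹ of itself. At 44 min, alder's Z stands at 45.8 %, under the 54.7 % where the steps to and from Z balance, and ash, with the same charge, passes half at 77.0 min. Oak, with 1.50 clock minutes to each minute, passes that share at 51.4 min, which is θ = 77.1 min against the 77.0 min of ash.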